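The constants split this network into two clocks, and I reckon with the rate of target formation and what slows it, the exits to dormant form and isomer of the product B included.

    substrate ⇌ target (K1 = 29, k1 = 0.00220 /s)
    substrate + catalyst ⇌ isomer of the product A + catalyst, rate k2*[substrate]*[catalyst] forward; the back reaction follows from the equilibrium constant (K2 = 0.70, k2 = 49.5 /M/s)
    substrate + catalyst ⇌ isomer of the product B + catalyst, rate k3*[substrate]*[catalyst] forward; the back reaction follows from the equilibrium constant (K3 = 1.26, k3 = 0.924 /M/s)
    substrate ⇌ dormant form (K4 = 4.5, k4 = 0.00126 /s)

| flask | substrate | catalyst | remark | time |
|---|---|---|---|---|
| delta | 0.20 M | 0.56 mM | one stirred flow tank at steady state, fed with the mixture as stated, mean residence time 5.0 min |  |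
| alpha | 0.20 M | 0.56 mM | one stirred flow tank at steady state, fed with the mixture as stated, mean residence time 15.0 min |  |
| beta | 0.20 M | 0.56 mM | a closed flask charged with all of it at once and left for 5.0 min | 5.0 min |
| gamma | 0.20 M (fed, over 4.00 min) | 0.56 mM | a stirred flask in which substrate is dosed at a steady rate over 4.00 min without added volume, worked up at 5.0 min | 5.0 min |

1. the set-up with the highest amount of target at the outlet or at the end, in percent of the substrate put in ("none" if the first two lie within 2 percentage points) (delta / alpha / beta / gamma / none)
2. amount of target at the outlet or at the end, in percent of the substrate put in, delta
3. amount of target at the outlet or at the end, in percent of the substrate put in, alpha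
4. amount of target at the outlet or at the end, in percent of the substrate put in, beta
5. amount of target at the outlet or at the end, in percent of the substrate put in, gamma

- the stated concentrations are those of everything mixed, before any reaction; amounts are the same in each set-up
- the feed brings no volume worth counting
- run time (beta): 5.0 min

In beta, the closed flask, target starts forming at 0.0264 M/min; held for the whole run, that rate gives 66.0 % of the charge. The first slowing comes from the catalyst. Its pseudo-first-order exchange of substrate with isomer of the product A relaxes with time constant 0.248 min, far shorter than the 7.58 min of the step to target. So I treat the two as one pool in quasi-equilibrium, in which substrate holds the share 0.588, and the rate drops by that factor at once. First pass: 38.8 %.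

But the pool drains through three exits, to target, dormant form and isomer of the product B. This gives the pool drain constant, the substrate share times the sum of the three exit constants, 0.140 /min. Going round once more, the rate in beta decays with this constant to 0.496 of its value by the end, a mean factor of 0.719, so beta gives 27.9 %. I leave out the way back from target and dormant form.

In a tank the rate stands at its outlet value, slowed by one over one plus the drain constant times the residence time, which gives 22.8 % for delta and 37.5 % for alpha. In gamma the pool fills during dosing and then drains, leaving 66.5 % at the end. Target takes the share 55.3 % of what has left the pool, so gamma gives 18.5 %. I therefore put alpha first.

The forecast gives 23.2 % for delta, 38.8 % for alpha, 28 % for beta and 19.1 % for gamma, with alpha best, holding that “target yield is therefore set by the time available”.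

The simulation gives 23.2 %, 38.8 %, 28.0 % and 19.0 % in that order, with alpha best. The drain constant leaves 49.6 % of the charge in the pool of beta, and beta holds 29.0 % of substrate plus 21.4 % of isomer of the product A. The largest single effect behind the lead of alpha over gamma is the return of isomer of the product A to substrate: with it taken away, gamma minus alpha goes from −20 percentage points to 0.36 points and the answer to best turns. For gamma read at 8.0 min, the drain constant leaves 43.6 % in the pool, hence 31.2 % of target; the computed flask holds 31.1 %.

The constants were chosen freely; the result is computed.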